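**Plan**
- Retrosynthetic cuts, in order: (i) the two catechol OH groups meta to the ethylene chains are traced back to OMe; (ii) the biaryl C–C bond is cut; (iii) the CH2–CH2 bridge of the resulting monomer is cut as a C=C.
- Enabling feature: both halves are the same unit, 4-[2-(3-methoxyphenyl)ethyl]catechol. In catechol ring A the biaryl bond starts at the carbon ortho to the OH that is para to the chain. In catechol ring B it ends at the carbon ortho to the chain and para to the oxygen that is meta to the chain. This is the ortho–meta pattern in which a 4-alkylguaiacol dimerises at an anode, so one vanillin-derived monomer serves as both the radical and the nucleophile.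
- Forward: O-benzylvanillin and a 3-methoxybenzyl phosphonate give the stilbene. One hydrogenation (C=C and OBn together) gives the guaiacol monomer. Anodic dehydrodimerisation follows, without halide, boron or metal. Chelation-directed cleavage then removes only the two guaiacol OMe groups.
- No ring is built; all four benzene rings are purchased, and the chain is joined before the biaryl bond.
- Stereochemistry: there is no stereocentre, and the axis carries only OH and CH2CH2Ar besides two H in its ortho positions.

Key step: step 3

Assumption: the SMILES has no stereodescriptor and a biaryl axis with only two non-hydrogen ortho substituents is not configurationally stable. The target is therefore treated as achiral and no enantioselective operation is needed.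

Step 1
Reactants: 1 4-(benzyloxy)-3-methoxybenzaldehyde (O-benzylvanillin); 2 diethyl (3-methoxybenzyl)phosphonate
Product: 4 (E)-1-(benzyloxy)-2-methoxy-4-[2-(3-methoxyphenyl)ethenyl]benzene, via potassium phosphonate carbanion 3 (not isolated)
Conditions: KOtBu (1.2 equiv), THF, 0 °C, then 1, 0 °C to rt
Reagents that add atoms: none
Why: Horner–Wadsworth–Emmons olefination of a non-enolisable benzaldehyde with a benzylic phosphonate carbanion should give mainly the E-stilbene, and the alkene geometry is irrelevant because the double bond is saturated in step 2.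

Step 2
Reactants: 4 (E)-1-(benzyloxy)-2-methoxy-4-[2-(3-methoxyphenyl)ethenyl]benzene
Product: 6 2-methoxy-4-[2-(3-methoxyphenyl)ethyl]phenol, via saturated benzyl ether 5 (not isolated)
Conditions: H2 (1 atm), 10% Pd/C, EtOAc/EtOH, rt
Reagents that add atoms: none
Why: Heterogeneous catalytic hydrogenation should saturate the stilbene C=C first and then hydrogenolyse the benzyl ether, while the aryl methyl ethers and the arenes are inert at 1 atm and rt.

Step 3
Reactants: 6 2-methoxy-4-[2-(3-methoxyphenyl)ethyl]phenol (two molecules)
Product: 8 3,4'-dimethoxy-2',5-bis[2-(3-methoxyphenyl)ethyl]-[1,1'-biphenyl]-2,5'-diol, via phenoxyl radical 7 (not isolated)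
Conditions: BDD anode, Ni cathode, undivided cell, constant current ca. 3–5 mA cm⁻², ca. 1 F per mol of 6, Et3NMe⁺ MeOSO3⁻ (ca. 0.1 M), HFIP, 50 °C; unreacted 6 recovered
Reagents that add atoms: none
Why: The free 4-alkylguaiacol ring is the most easily oxidised part of 6, so at the BDD anode the HFIP-solvated phenol loses one electron and its O–H proton to give phenoxyl radical 7, whose spin density lies on O, C2 (OMe), C4 (chain) and C6, only C6 being unsubstituted; C6 of 7 attacks a second, unoxidised molecule of 6 at C5 (para to OMe, ortho to the chain, meta to OH), and a second electron transfer plus loss of two protons, which leave as H2 at the cathode, rearomatise both rings to 8. The closest known reaction type is the anodic dehydrogenative ortho–meta homocoupling of 4-alkyl-2-methoxyphenols to non-symmetrical 2,5'-biphenols at BDD in HFIP, a sibling of the anodic phenol–arene cross-coupling. No ring is closed and no stereocentre arises, and the new axis, flanked only by OH, CH2CH2Ar and two H, should rotate freely. The step needs site selectivity (C6–C5' instead of the symmetrical C6–C6' dimer or C–O coupling), which is secured by a radical-plus-neutral-arene pathway rather than radical–radical recombination: low current density and a concentrated solution keep 7 scarce relative to 6, and hydrogen bonding of HFIP to the phenolic oxygen shields O and damps the OH-directed positions, so that OMe directs the nucleophilic partner to C5. It also needs ring selectivity, which the substrate supplies, because the 3-alkylanisole rings carry a single oxygen, are expected to be clearly harder to oxidise and poorer partners for the electrophilic radical, and because C6 is meta to the chain and cannot reach the anisole ring of its own molecule. Over-oxidation of 8 should be limited by its HFIP solvation, by the twisted axis and by stopping the electrolysis near the theoretical charge.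

Step 4
Reactants: 8 3,4'-dimethoxy-2',5-bis[2-(3-methoxyphenyl)ethyl]-[1,1'-biphenyl]-2,5'-diol
Product: 10 isoplagilin (2',5-bis[2-(3-methoxyphenyl)ethyl]-[1,1'-biphenyl]-2,3,4',5'-tetrol), via bis(chloroaluminium catecholate) 9 (not isolated)
Conditions: AlCl3 (3 equiv), pyridine (12 equiv), CH2Cl2, reflux, Ar; then degassed 2 M HCl, 0 °C
Reagents that add atoms: none
Why: In this chelation-directed cleavage of alkyl o-hydroxyphenyl ethers each free phenol binds aluminium and the neighbouring OMe closes a five-membered chelate that activates its methyl group for SN2 removal by pyridine, whereas the two 3-alkylanisole OMe groups have no adjacent OH, are not chelated and should survive the pyridine-tempered Lewis acid.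

**Compound list**
1 | 4-(benzyloxy)-3-methoxybenzaldehyde (O-benzylvanillin) | COc1cc(C=O)ccc1OCc1ccccc1 | starting material
2 | diethyl (3-methoxybenzyl)phosphonate | CCOP(=O)(Cc1cccc(OC)c1)OCC | starting material
3 | potassium salt of the benzylic carbanion of 2 | CCOP(=O)([CH-]c1cccc(OC)c1)OCC.[K+] | intermediate
4 | (E)-1-(benzyloxy)-2-methoxy-4-[2-(3-methoxyphenyl)ethenyl]benzene | COc1cccc(/C=C/c2ccc(OCc3ccccc3)c(OC)c2)c1 | intermediate
5 | 1-(benzyloxy)-2-methoxy-4-[2-(3-methoxyphenyl)ethyl]benzene | COc1cccc(CCc2ccc(OCc3ccccc3)c(OC)c2)c1 | intermediate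
6 | 2-methoxy-4-[2-(3-methoxyphenyl)ethyl]phenol | COc1cccc(CCc2ccc(O)c(OC)c2)c1 | intermediate
7 | 2-methoxy-4-[2-(3-methoxyphenyl)ethyl]phenoxyl radical | COc1cccc(CCc2ccc([O])c(OC)c2)c1 | intermediate
8 | 3,4'-dimethoxy-2',5-bis[2-(3-methoxyphenyl)ethyl]-[1,1'-biphenyl]-2,5'-diol | COc1cccc(CCc2cc(OC)c(O)c(-c3cc(O)c(OC)cc3CCc3cccc(OC)c3)c2)c1 | intermediate
9 | bis(chloroaluminium catecholate) of 10 (idealised, pyridine ligands omitted) | COc1cccc(CCc2cc3O[Al](Cl)Oc3c(-c3cc4O[Al](Cl)Oc4cc3CCc3cccc(OC)c3)c2)c1 | intermediate
10 | isoplagilin | COc1cccc(CCc2cc(O)c(O)c(-c3cc(O)c(O)cc3CCc3cccc(OC)c3)c2)c1 | target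

Total step count: 4. Longest linear sequence: 4.

**Steps most likely to fail**

Step 3.
- What may go wrong: coupling at the wrong site (symmetrical ortho–ortho dimerisation, C–O coupling, attack on an anisole ring). Benzylic oxidation by way of a p-quinone methide is a second risk, and further oxidation of the biphenol to oligomers a third.
- Fallback, from 2 back to 8: the biaryl bond is made by Suzuki–Miyaura coupling before the arms are attached, with the regiochemistry fixed by purchased bromides.
- Commercial 5-bromovanillin and 6-bromovanillin are O-benzylated (BnBr, K2CO3, DMF). This gives 4-(benzyloxy)-3-bromo-5-methoxybenzaldehyde F1 and 4-(benzyloxy)-2-bromo-5-methoxybenzaldehyde F2.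
- Miyaura borylation of F1 (B2pin2, Pd(dppf)Cl2, KOAc, dioxane, 90 °C) gives 4-(benzyloxy)-3-methoxy-5-(4,4,5,5-tetramethyl-1,3,2-dioxaborolan-2-yl)benzaldehyde F3.
- Coupling of F3 with the activated bromide F2 (Pd(OAc)2, SPhos, K2CO3, dioxane/H2O, 80 °C) gives 2',5-bis(benzyloxy)-3',4-dimethoxy-[1,1'-biphenyl]-2,5'-dicarbaldehyde F4.
- A double Horner–Wadsworth–Emmons reaction with 2 (2.4 equiv, KOtBu, THF) gives the bis[(E)-3-methoxystyryl] bis(benzyl ether) biaryl F5.
- H2 with Pd/C saturates both alkenes and removes both benzyl groups to deliver 8.

Step 4.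
- What may go wrong: incomplete cleavage at the hindered ring A, slow loss of the anisole methyl groups on prolonged heating, or air oxidation of the catechols during work-up.
- Fallback, from 8 to 10: oxidative instead of Lewis-acidic demethylation. IBX (stabilised formulation, 2.5 equiv, THF, rt, dark) ligates only free phenols and delivers oxygen to the OMe-bearing ortho carbon.
- Loss of methanol gives the bis(ortho-quinone) F6, which is reduced in the same flask with aqueous Na2S2O4 to 10. The anisole ethers cannot take part because they lack a phenolic OH.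

Step 1.
- What may go wrong: sluggish addition of the only weakly stabilised carbanion to the electron-rich aldehyde, leading to incomplete conversion.
- Fallback, from 1 to 4: Wittig methylenation of 1 (MePPh3Br, KOtBu, THF) gives 1-(benzyloxy)-4-ethenyl-2-methoxybenzene F7.
- A Heck reaction of F7 with 3-iodoanisole (Pd(OAc)2, P(o-tol)3, K2CO3, DMF, 100 °C) gives 4.

**Further compounds**
F1 | step 3 | 4-(benzyloxy)-3-bromo-5-methoxybenzaldehyde | COc1cc(C=O)cc(Br)c1OCc1ccccc1
F2 | step 3 | 4-(benzyloxy)-2-bromo-5-methoxybenzaldehyde | COc1cc(C=O)c(Br)cc1OCc1ccccc1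
F3 | step 3 | 4-(benzyloxy)-3-methoxy-5-(4,4,5,5-tetramethyl-1,3,2-dioxaborolan-2-yl)benzaldehyde | COc1cc(C=O)cc(B2OC(C)(C)C(C)(C)O2)c1OCc1ccccc1
F4 | step 3 | 2',5-bis(benzyloxy)-3',4-dimethoxy-[1,1'-biphenyl]-2,5'-dicarbaldehyde | COc1cc(C=O)cc(-c2cc(OCc3ccccc3)c(OC)cc2C=O)c1OCc1ccccc1
F5 | step 3 | 2,5'-bis(benzyloxy)-3,4'-dimethoxy-2',5-bis[(E)-2-(3-methoxyphenyl)ethenyl]-1,1'-biphenyl | COc1cccc(/C=C/c2cc(OC)c(OCc3ccccc3)c(-c3cc(OCc4ccccc4)c(OC)cc3/C=C/c3cccc(OC)c3)c2)c1
F6 | step 4 | bis(ortho-quinone) of 10 | COc1cccc(CCC2=CC(=O)C(=O)C(C3=CC(=O)C(=O)C=C3CCc3cccc(OC)c3)=C2)c1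
F7 | step 1 | 1-(benzyloxy)-4-ethenyl-2-methoxybenzene | C=Cc1ccc(OCc2ccccc2)c(OC)c1
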